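I followed one molecule.

| setting | grey | amber | south-east | north-west | south-west | south | east |
|---|---|---|---|---|---|---|---|
| starting complex | 0.22 M | 0.72 M | 0.40 M | 2.5 M | 0.25 M | 1.2 M | 0.80 M |
| incoming ligand | 2.4 M | 2.4 M | 2.40 M | 2.40 M | 2.40 M | 2.40 M | 2.40 M |
| remark | run made earlier | run made earlier |  |  |  |  |  |
| time |  |  | 5.0 min | 5.0 min | 5.0 min | 5.0 min | 5.0 min |

| grey: time / min | grey: complex with one exchanged / % | amber: time / min | amber: complex with one exchanged / % |
|---|---|---|---|
| 0.333 | 21.2 | 0.333 | 20.1 |
| 0.833 | 43.1 | 0.833 | 40.2 |
| 1.50 | 59.0 | 1.50 | 55.0 |
| 2.50 | 70.7 | 2.50 | 64.7 |
| 4.00 | 74.4 | 4.00 | 66.7 |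

(scatter of a reading: 0.5 percentage points)

- the flasks put in order of amount of complex with one exchanged, in percent of the starting complex charged, best first, at 5.0 min (south-east / north-west / south-west / south / east)
- the amount of complex with one exchanged, in percent of the starting complex charged of the flask you put first, at 5.0 min
- the amount of complex with one exchanged, in percent of the starting complex charged of the flask you put last, at 5.0 min



At its fork, a molecule of starting complex either became complex with one exchanged or went elsewhere. So I took the loss odds at the last readings, the share not found there over the share found there. They were 0.344 in grey and 0.499 in amber, higher at the larger charge. The curves were flattening, so I let these readings stand for the asked time.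

For north-west, the largest charge, I bracketed the yield of complex with one exchanged. From above stood amber's 66.7%, provided the yield keeps falling with charge. From below stood 39.3%, the straight line through the two yields, provided the fall doesn't steepen with charge. To tighten this, I supposed a competitor growing with the charge, which makes the odds, not the yield, linear in charge. The charge slope, the rise of the loss odds per unit of charge, was 0.310 L mol⁻¹, on a base of 0.276. That gave north-west 48.7% and south-west 73.9%.

The forecast said south-west > south-east > east > south > north-west, with 75% first and 50% last, and called the far end “a long extrapolation and so uncertain”. Its low lay inside my bracket, above my figure, and its top was also above mine.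

The flasks gave south-west > south-east > east > south > north-west, with south-west at 72.0%, and north-west at 51.6%, inside its bracket.

    starting complex + incoming ligand ⇌ leaving ligand + complex with one exchanged (K = 14.0, k = 0.00490 L mol⁻¹ s⁻¹)
    complex with one exchanged + incoming ligand ⇌ leaving ligand + complex with two exchanged (K = 8.70, k = 4.30 × 10⁻⁴ L mol⁻¹ s⁻¹)
    leaving ligand + starting complex → side product (k = 0.00830 L mol⁻¹ s⁻¹)
    complex with two exchanged + incoming ligand ⇌ leaving ligand + complex with three exchanged (K = 0.290, k = 0.0430 L mol⁻¹ s⁻¹)

In these equations starting complex forks: it meets incoming ligand or leaving ligand. One further flask was like north-west but with 0.96 M of incoming ligand, the limiting reagent at 0.384 equiv. I multiplied the charge term, built on the slope 0.310 L mol⁻¹, by the ligand ratio 2.50. This gave odds of 2.22, or 31.1% kept. That flask gave 32.2% of complex with one exchanged, but its remainder was not all lost: at 5.00 min side product stood at 29.0%, and starting complex, the largest holder, at 38.0%.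

(The runs are calculated with constants of no real substance, and the scatter is random.)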